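## The problem

Target 18 is an isoflavone: a benzopyranone (rings A and C) that carries at C3 a phloroglucinol-derived ring B. Ring B is fully differentiated, with free hydroxyls at C2' and C6', a methyl ether at C4' and a prenyl group at C3', wedged between the C2' hydroxyl and the C4' methoxyl. There is no stereocentre, so the task is one of regiochemistry and chemoselectivity. Four substituents must be placed on a symmetric phloroglucinol core, and the one unsubstituted ring-B carbon (C5') stays strongly nucleophilic throughout. The C3–C1' bond is flanked by two ortho oxygens, so forming it late at a di-ortho-substituted carbon is unattractive. The prenyl group cyclises onto a neighbouring phenol under Brønsted or Lewis acid and does not survive hydrogenolysis, the pyranone opens in strong base, and three phenols must be freed while the C4' methyl ether stays. The only stereochemical element on the way is the geometry of an enol ether double bond, which must place the acyl carbon cis to the aryloxy oxygen or be able to equilibrate. The enabling feature is that C4a of ring A lies para to the C7 oxygen and ortho to O1. In a resorcinol diether this is the most nucleophilic carbon, and an acyl carbon tethered through O1–C2=C3 reaches it through a six-membered transition state, so ring C can be closed at C4–C4a on a ring A that is bought as a phenol.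

## Retrosynthesis

**18 to 16 and 17.** The C2''=C3'' double bond of the prenyl group is cut, which leads back to the allyl compound 16 and 2-methylbut-2-ene 17 (cross-metathesis). The trisubstituted alkene is the most acid-sensitive group of the target, and a monosubstituted allyl group can pass through the acidic ring closure and the Lewis-acid deprotection without chroman formation. Direct C-prenylation of a phloroglucinol would be unselective. The forward step must tolerate three free phenols and must not move the double bond into conjugation.

**16 to 15.** Three O–benzyl bonds are cut. Benzyl ethers withstand the basic alkylation and enolate steps and a mild acid anhydride, and they can be removed with BCl3 without hydrogen, which would saturate the allyl group and the C2=C3 bond. The C4' methyl ether is not chelated and should stay. Acetal protecting groups would not survive the acylation, and silyl ethers would not survive the early base steps.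

**15 to 13 (key disconnection).** The C4–C4a bond is cut, which opens ring C to the 3-aryloxy-2-arylacrylic acid 13; in the flask it is activated as the mixed anhydride 14. Two neighbouring cuts were weighed against this one:
- Closure at O1–C2 from a deoxybenzoin would need an intermolecular acylation of a resorcinol under conditions that benzyl ethers and the electron-rich ring B would not tolerate.
- A coupling at C3–C1' would need a ring-B organometallic. This cannot be made regioselectively, because C1' and C5' are both flanked by two oxygens, and the coupling would be at a di-ortho-substituted carbon.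

The chosen cut removes ring C and reduces ring A to a commercial phenol. The forward reaction must acylate ring A para to the benzyloxy group, leave ring B, the allyl group and the benzyl ethers alone, and accept either enol ether geometry.

**13 to 12, then 12 to 10 and 11.** Hydrolysis of the methyl ester 12 gives the acid. The O1–C2 vinyl ether bond of 12 is then cut, giving 3-(benzyloxy)phenol 11 and the enol tosylate 10 (addition–elimination at the β-carbon of an acrylate). The alternative of adding the phenol to a propiolate and then arylating the α-carbon again needs the inaccessible ring-B organometallic. The cut separates ring A completely from the ring-B fragment.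

**10 to 9 to 8.** The sulfonate is removed to the enol 9. The C2–C3 bond (chromone numbering) is then cut, a crossed Claisen condensation of the arylacetate 8 with a formate ester, which supplies the future C2. The forward step needs only the acidity of the benzylic CH2 group.

**8 to 7 to 6.** The ester carbon (the future C4) is removed by a one-carbon homologation of aldehyde 6 through nitrile 7. A benzylic halide and cyanide route is avoided because a 2,4,6-trioxygenated benzylic cation would alkylate the free C5' position of another molecule. An isocyanide-based reductive cyanation works under base only.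

**6 to 5 to 4, then 4 to 2 and 3, then 2 to 1.** Two benzyl ethers are removed to give 5. The C3'–C1'' bond is cut by an aromatic Claisen rearrangement of the allyl ether 4. The formyl group blocks C1, so the allyl group can only go to C3, between the new phenol and the methoxyl. Ether 4 comes from 2 and allyl bromide 3, and 2 from 4-O-methylation of the symmetric 2,4,6-trihydroxybenzaldehyde 1. The formyl carbon of 1 sets 4-OH apart from 2-OH and 6-OH, directs the Claisen shift, and ends as C3 of the chromone, so the crowded C3–C1' bond is never made.

## Roads not taken

**Alternative 1: aryne oxa-Claisen for ring B.** The cut is at C4'–O and C3'–C1'' of ring B. Fluoride would generate the aryne A3 (3,5-bis(methoxymethoxy)benzyne). The ether oxygen of 3-methoxy-3-methylbut-1-ene A2 adds at the future C4', and the 1,1-dimethylallyl unit shifts to the neighbouring carbon with allylic transposition. This gives A1 with the methoxyl and the prenyl group ortho to each other in one step.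
- Merits: the two hardest ring-B substituents arrive together in the right relationship, with no allyl-to-prenyl metathesis.
- Weak points: no ring closes and nothing of the isoflavone core is made. The aryne precursor takes several steps. The ether may also transfer its methyl group or react through its alkene. A1 must still be metallated between its two acetal ethers and joined to a chromone at a di-ortho-substituted carbon. The acetals must finally be removed with acid next to a prenyl group, the conditions under which a chroman forms.
- Comparison: this road is better at installing the prenyl and methoxyl groups and needs no ruthenium step. The chosen plan sets against it that the C3–C1' bond is inherited from the aldehyde carbon of 1, that every acid step is run on an allyl compound, and that its ring-B chemistry is classical.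

**Alternative 2: Danheiser benzannulation of ring B onto the chromone.** Three bonds of ring B are cut (C6'–C1', C2'–C3', C5'–C6'). Thermolysis of cyclobutenone A5 (3-methoxy-2-prenylcyclobut-2-en-1-one) with the chromon-3-yl siloxyalkyne A6 would pass through a vinylketene, a [2+2] adduct and a dienylketene to the phenol A4.
- Merits: it is the most convergent route. The mechanism fixes the regiochemistry, the three ring-B oxygens emerge already differentiated, the prenyl group comes in intact, and the C3–C1' bond is not made by coupling.
- Weak points: both partners are demanding. A siloxyalkyne on a chromone requires ynolate chemistry next to a Michael-accepting pyranone. The electron-poor chromonyl group lowers the nucleophilicity the alkyne needs towards the vinylketene. The prenyl alkene of A5 can be trapped by its own ketene.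
- Comparison: this road is superior in convergence and in step count after the building blocks. The chosen plan answers with commercial or near-commercial inputs and a key step of a known reaction class.

**Alternative 3: ring A as a vinylogous ester, aromatised late.** The cut is at C4–C4a and O1–C2 together. The kinetic lithium enolate of 3-(allyloxy)cyclohex-2-en-1-one A8 would be C-acylated by the β-methoxyacryloyl chloride A9. The enol oxygen would then displace methoxide to give the dihydrochromenone A7.
- Merits: no electrophilic aromatic substitution is needed, so there is no regiochemical question on ring A and no acid near ring B. The prenyl group could be carried intact.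
- Weak points: O-acylation competes with C-acylation for an acid chloride flanked by a di-ortho-substituted aryl group. Ring A must afterwards be dehydrogenated in the presence of a prenyl group and an electron-rich ring B. The acetal ethers again come off under acid beside the prenyl group. A9 needs the same ring-B arylacetate and formylation chemistry as the chosen route, so nothing is saved there.
- Comparison: this road is better in avoiding the Friedel–Crafts selectivity questions and the metathesis. The chosen plan sets against it an aromatic ring A bought ready-made and no late oxidation.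

Key step: step 11

Remark on the chemistry: compounds 9, 10, 12, 13 and 14 are drawn as Z isomers (carbonyl group cis to the C3 oxygen). This is the geometry expected from chelation-controlled sulfonylation and substitution with retention. Any E isomer formed alongside is carried on, because step 11 equilibrates the two.

## Route

Step 1
Reactants: 1 2,4,6-trihydroxybenzaldehyde
Product: 2 2,6-dihydroxy-4-methoxybenzaldehyde
Conditions: Me2SO4 (1.0 equiv), K2CO3 (1.0 equiv), acetone, rt
Reagents that add atoms: dimethyl sulfate, COS(=O)(=O)OC
Why: Williamson etherification; the 4-OH is para to the formyl group, is the most acidic and is not held in a hydrogen bond to the carbonyl, so one equivalent of base and alkylating agent should react there first.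

Step 2
Reactants: 2 2,6-dihydroxy-4-methoxybenzaldehyde; 3 allyl bromide
Product: 4 2-(allyloxy)-6-hydroxy-4-methoxybenzaldehyde
Conditions: K2CO3, acetone, reflux
Reagents that add atoms: none
Why: Williamson etherification; the two remaining hydroxyls are equivalent, and after the first is alkylated the second is held in a stronger chelate with the formyl oxygen, so the reaction should stop at the monoallyl ether.

Step 3
Reactants: 4 2-(allyloxy)-6-hydroxy-4-methoxybenzaldehyde
Product: 5 3-allyl-2,6-dihydroxy-4-methoxybenzaldehyde
Conditions: PhNEt2, 190 °C
Reagents that add atoms: none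
Why: Aromatic Claisen rearrangement; C1 carries the formyl group, so the [3,3] shift can only deliver the allyl group to C3, and tautomerisation restores the phenol, which fixes the allyl group between the C2 oxygen and the C4 methoxyl.

Step 4
Reactants: 5 3-allyl-2,6-dihydroxy-4-methoxybenzaldehyde
Product: 6 3-allyl-2,6-bis(benzyloxy)-4-methoxybenzaldehyde
Conditions: BnBr, K2CO3, KI (cat.), DMF, 60 °C
Reagents that add atoms: benzyl bromide, BrCc1ccccc1
Why: Williamson etherification of both chelated phenols; a dipolar solvent and gentle heating are chosen because the hydroxyl between the formyl and allyl groups is hindered.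

Step 5
Reactants: 6 3-allyl-2,6-bis(benzyloxy)-4-methoxybenzaldehyde
Product: 7 2-[3-allyl-2,6-bis(benzyloxy)-4-methoxyphenyl]acetonitrile
Conditions: TosMIC, t-BuOK, DME, −40 °C; then MeOH, reflux
Reagents that add atoms: p-toluenesulfonylmethyl isocyanide (TosMIC), Cc1ccc(cc1)S(=O)(=O)C[N+]#[C-]
Why: Van Leusen reductive cyanation; the isocyanide anion adds to the aldehyde, the oxazoline adduct opens to an N-formyl enamine, and methanolysis with loss of sulfinate gives the homologous nitrile under base only, so no benzylic cation that could attack C5' is ever formed.

Step 6
Reactants: 7 2-[3-allyl-2,6-bis(benzyloxy)-4-methoxyphenyl]acetonitrile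
Product: 8 methyl 2-[3-allyl-2,6-bis(benzyloxy)-4-methoxyphenyl]acetate
Conditions: HCl (anhydrous), MeOH, 0 °C to rt; then H2O
Reagents that add atoms: methanol, CO; water, O
Why: Pinner reaction; methanol adds to the protonated nitrile to give the imidate hydrochloride, which water converts into the methyl ester, and anhydrous methanolic acid at room temperature should leave the aryl benzyl ethers and the allyl group untouched.

Step 7
Reactants: 8 methyl 2-[3-allyl-2,6-bis(benzyloxy)-4-methoxyphenyl]acetate
Product: 9 methyl (Z)-2-[3-allyl-2,6-bis(benzyloxy)-4-methoxyphenyl]-3-hydroxyacrylate (enol form of the α-formyl ester)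
Conditions: NaH, HCO2Me, THF, 0 °C to rt; aq. HCl work-up
Reagents that add atoms: methyl formate, COC=O
Why: Crossed Claisen condensation; the arylacetate enolate is formylated and the equilibrium is pulled over by deprotonation of the product, which on acidification should exist as the hydrogen-bonded Z enol.

Step 8
Reactants: 9 methyl (Z)-2-[3-allyl-2,6-bis(benzyloxy)-4-methoxyphenyl]-3-hydroxyacrylate
Product: 10 methyl (Z)-2-[3-allyl-2,6-bis(benzyloxy)-4-methoxyphenyl]-3-(tosyloxy)acrylate
Conditions: TsCl, N-methylimidazole, LiOH, CH2Cl2, 0 °C
Reagents that add atoms: p-toluenesulfonyl chloride, Cc1ccc(cc1)S(Cl)(=O)=O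
Why: O-Sulfonylation of an enolate; lithium chelation between the enolate and ester oxygens should keep the new sulfonyloxy group cis to the ester (Z), while N-methylimidazole delivers the sulfonyl group as its sulfonylimidazolium salt.

Step 9
Reactants: 10 methyl (Z)-2-[3-allyl-2,6-bis(benzyloxy)-4-methoxyphenyl]-3-(tosyloxy)acrylate; 11 3-(benzyloxy)phenol
Product: 12 methyl (Z)-2-[3-allyl-2,6-bis(benzyloxy)-4-methoxyphenyl]-3-[3-(benzyloxy)phenoxy]acrylate
Conditions: Cs2CO3, MeCN, rt
Reagents that add atoms: none
Why: Nucleophilic vinylic substitution by addition–elimination; the phenoxide adds to the β-carbon of the acrylate and the tosylate leaves from the short-lived ester-stabilised carbanion, which is expected to occur mainly with retention of geometry.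

Step 10
Reactants: 12 methyl (Z)-2-[3-allyl-2,6-bis(benzyloxy)-4-methoxyphenyl]-3-[3-(benzyloxy)phenoxy]acrylate
Product: 13 (Z)-2-[3-allyl-2,6-bis(benzyloxy)-4-methoxyphenyl]-3-[3-(benzyloxy)phenoxy]acrylic acid
Conditions: LiOH·H2O, THF/MeOH/H2O, 40 °C; then aq. HCl to pH 3, 0 °C
Reagents that add atoms: lithium hydroxide, [Li+].[OH-]
Why: Ester saponification; β-alkoxyacrylates of this 2-aryl type are known to give their acids with the enol ether intact, and cold, brief acidification should avoid hydrolysis of the enol ether.

Step 11
Reactants: 13 (Z)-2-[3-allyl-2,6-bis(benzyloxy)-4-methoxyphenyl]-3-[3-(benzyloxy)phenoxy]acrylic acid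
Product: 15 3-[3-allyl-2,6-bis(benzyloxy)-4-methoxyphenyl]-7-(benzyloxy)-4H-chromen-4-one, via mixed trifluoroacetic anhydride 14 (not isolated)
Conditions: (CF3CO)2O, CH2Cl2, 0 °C to rt
Reagents that add atoms: none
Why: Trifluoroacetic anhydride converts acid 13 into the mixed anhydride 14, which reacts as a push–pull acylium ion stabilised by the enol ether oxygen; this attacks ring A at the carbon ortho to the ether oxygen and para to the benzyloxy group, and loss of a proton from the arenium ion gives the pyranone. The closest known reaction type is the acid-mediated cyclisation of 3-aryloxyacrylic acids to chromones, an intramolecular Friedel–Crafts acylation. Ring C closes as a six-membered ring by electrophilic aromatic substitution at C4a, through a transition state that runs over O1–C2=C3–C4. No stereocentre is formed; the Z geometry holds the acyl carbon cis to the aryloxy group, and an E isomer should equilibrate under the acidic conditions, either through the acylium ion, whose ketene–oxocarbenium resonance form has a single C2–C3 bond, or by reversible protonation at the α-carbon (the future C3). The step needs regioselectivity on ring A, for C4a over the carbon between the two oxygens, which para activation by the benzyloxy group and the lower crowding secure. It also needs chemoselectivity against ring B, which cannot be reached at carbon without forming a four-membered ring and whose ortho ether oxygens are weak nucleophiles that would have to lose a benzyl cation. The allyl group and the benzyl ethers are carried because they should tolerate trifluoroacetic acid at 0 °C, whereas a prenyl group next to an oxygen would not.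

Step 12
Reactants: 15 3-[3-allyl-2,6-bis(benzyloxy)-4-methoxyphenyl]-7-(benzyloxy)-4H-chromen-4-one
Product: 16 3-(3-allyl-2,6-dihydroxy-4-methoxyphenyl)-7-hydroxy-4H-chromen-4-one
Conditions: BCl3, C6HMe5, CH2Cl2, −78 °C; then MeOH/H2O
Reagents that add atoms: none
Why: Lewis-acid debenzylation with a cation scavenger; BCl3 ionises the benzyl ethers at low temperature and pentamethylbenzene traps the benzyl cations before they can alkylate ring B, while the unchelated C4' methyl ether, the terminal alkene and the pyranone should be left alone.

Step 13
Reactants: 16 3-(3-allyl-2,6-dihydroxy-4-methoxyphenyl)-7-hydroxy-4H-chromen-4-one; 17 2-methylbut-2-ene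
Product: 18 7-hydroxy-3-[2,6-dihydroxy-4-methoxy-3-(3-methylbut-2-en-1-yl)phenyl]-4H-chromen-4-one
Conditions: second-generation Grubbs catalyst (5 mol %), 2-methylbut-2-ene (large excess), CH2Cl2, 40 °C, sealed tube
Reagents that add atoms: none
Why: Olefin cross-metathesis; the terminal allyl alkene exchanges its methylene for the isopropylidene unit of the excess trisubstituted alkene with release of propene, and the electron-poor C2=C3 bond of the chromone does not take part.

## Compound list

1 | 2,4,6-trihydroxybenzaldehyde | O=Cc1c(O)cc(O)cc1O | starting material
2 | 2,6-dihydroxy-4-methoxybenzaldehyde | O=Cc1c(O)cc(OC)cc1O | intermediate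
3 | allyl bromide | C=CCBr | starting material
4 | 2-(allyloxy)-6-hydroxy-4-methoxybenzaldehyde | O=Cc1c(OCC=C)cc(OC)cc1O | intermediate
5 | 3-allyl-2,6-dihydroxy-4-methoxybenzaldehyde | O=Cc1c(O)c(CC=C)c(OC)cc1O | intermediate
6 | 3-allyl-2,6-bis(benzyloxy)-4-methoxybenzaldehyde | O=Cc1c(OCc2ccccc2)c(CC=C)c(OC)cc1OCc1ccccc1 | intermediate
7 | 2-[3-allyl-2,6-bis(benzyloxy)-4-methoxyphenyl]acetonitrile | N#CCc1c(OCc2ccccc2)c(CC=C)c(OC)cc1OCc1ccccc1 | intermediate
8 | methyl 2-[3-allyl-2,6-bis(benzyloxy)-4-methoxyphenyl]acetate | COC(=O)Cc1c(OCc2ccccc2)c(CC=C)c(OC)cc1OCc1ccccc1 | intermediate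
9 | methyl (Z)-2-[3-allyl-2,6-bis(benzyloxy)-4-methoxyphenyl]-3-hydroxyacrylate | COC(=O)/C(=C\O)c1c(OCc2ccccc2)c(CC=C)c(OC)cc1OCc1ccccc1 | intermediate
10 | methyl (Z)-2-[3-allyl-2,6-bis(benzyloxy)-4-methoxyphenyl]-3-(tosyloxy)acrylate | COC(=O)/C(=C\OS(=O)(=O)c1ccc(C)cc1)c1c(OCc2ccccc2)c(CC=C)c(OC)cc1OCc1ccccc1 | intermediate
11 | 3-(benzyloxy)phenol | Oc1cccc(OCc2ccccc2)c1 | starting material
12 | methyl (Z)-2-[3-allyl-2,6-bis(benzyloxy)-4-methoxyphenyl]-3-[3-(benzyloxy)phenoxy]acrylate | COC(=O)/C(=C\Oc1cccc(OCc2ccccc2)c1)c1c(OCc2ccccc2)c(CC=C)c(OC)cc1OCc1ccccc1 | intermediate
13 | (Z)-2-[3-allyl-2,6-bis(benzyloxy)-4-methoxyphenyl]-3-[3-(benzyloxy)phenoxy]acrylic acid | OC(=O)/C(=C\Oc1cccc(OCc2ccccc2)c1)c1c(OCc2ccccc2)c(CC=C)c(OC)cc1OCc1ccccc1 | intermediate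
14 | (Z)-2-[3-allyl-2,6-bis(benzyloxy)-4-methoxyphenyl]-3-[3-(benzyloxy)phenoxy]acrylic trifluoroacetic anhydride | O=C(OC(=O)C(F)(F)F)/C(=C\Oc1cccc(OCc2ccccc2)c1)c1c(OCc2ccccc2)c(CC=C)c(OC)cc1OCc1ccccc1 | intermediate
15 | 3-[3-allyl-2,6-bis(benzyloxy)-4-methoxyphenyl]-7-(benzyloxy)-4H-chromen-4-one | C=CCc1c(OC)cc(OCc2ccccc2)c(-c2coc3cc(OCc4ccccc4)ccc3c2=O)c1OCc1ccccc1 | intermediate
16 | 3-(3-allyl-2,6-dihydroxy-4-methoxyphenyl)-7-hydroxy-4H-chromen-4-one | C=CCc1c(OC)cc(O)c(-c2coc3cc(O)ccc3c2=O)c1O | intermediate
17 | 2-methylbut-2-ene | CC=C(C)C | starting material
18 | 7-hydroxy-3-[2,6-dihydroxy-4-methoxy-3-(3-methylbut-2-en-1-yl)phenyl]-4H-chromen-4-one | COc1cc(O)c(-c2coc3cc(O)ccc3c2=O)c(O)c1CC=C(C)C | target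

## Step count and least certain steps

Total: 13 steps. Longest linear sequence: 13 steps (1 to 18); compounds 3, 11 and 17 enter as purchased materials.

**Step 11 (key step).** The push–pull acylium ion may close too slowly. If so, acyl transfer to an ortho benzyloxy oxygen of ring B (five-membered lactonisation with loss of a benzyl cation), trifluoroacetylation of ring B at C5', or incomplete equilibration of the enol ether geometry could take over. The fallback reverses the polarity of the same bond and sets out from 10. Substitution of the tosylate with commercial 5-(benzyloxy)-2-bromophenol (Cs2CO3, MeCN) should give methyl (Z)-2-[3-allyl-2,6-bis(benzyloxy)-4-methoxyphenyl]-3-[5-(benzyloxy)-2-bromophenoxy]acrylate F1. Bromine–lithium exchange (t-BuLi, THF, −100 °C) and attack of the aryllithium on the ester (Parham cyclisation) would close C4–C4a under basic conditions. The fallback comes back to the route at 15.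

**Step 9.** The phenoxide may attack sulfur instead of C3, transferring the sulfonyl group and returning the enolate of 9, or addition at the hindered β-carbon may be slow. The fallback sets out from 9 and uses a leaving group whose only electrophilic site is carbon. Deoxychlorination (PPh3, CCl4, MeCN) gives methyl (Z)-2-[3-allyl-2,6-bis(benzyloxy)-4-methoxyphenyl]-3-chloroacrylate F2. Substitution by 11, relayed by catalytic DABCO through the vinylammonium salt (Cs2CO3, MeCN), comes back at 12.

**Step 10.** Hydroxide may add to C3 and expel the aryloxide, cleaving the vinylogous carbonate, faster than it attacks the hindered ester carbonyl. The fallback sets out from 12 and breaks the alkyl–oxygen bond instead of the acyl–oxygen bond. LiI in refluxing ethyl acetate removes the methyl group by SN2 attack of iodide, and acidification of the lithium carboxylate comes back at 13. No new compound is made.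

**Step 5.** Addition to the hindered, electron-rich aldehyde may be poor, or the adduct may be diverted to an oxazole by loss of sulfinate before ring opening. The fallback sets out from 6 and is a sequence of four known steps:
- Wittig methoxymethylenation (Ph3PCH2OMe chloride, KN(SiMe3)2, THF) gives (E)-1-[3-allyl-2,6-bis(benzyloxy)-4-methoxyphenyl]-2-methoxyethene F3; the Z isomer formed with it serves equally.
- Mild hydrolysis (aq. HCO2H, THF) gives 2-[3-allyl-2,6-bis(benzyloxy)-4-methoxyphenyl]acetaldehyde F4.
- Pinnick oxidation (NaClO2, NaH2PO4, excess 17 as chlorine scavenger) gives 2-[3-allyl-2,6-bis(benzyloxy)-4-methoxyphenyl]acetic acid F5.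
- Methylation (MeI, K2CO3, DMF) comes back at 8.

**Step 13.** Hydride species formed from the catalyst may move the allyl double bond into conjugation, and the chelating free phenols may deactivate the catalyst. The fallback sets out from 16. Peracetylation (Ac2O, pyridine) gives 3-(3-allyl-2,6-diacetoxy-4-methoxyphenyl)-4-oxo-4H-chromen-7-yl acetate F6. Cross-metathesis with 17 under the same catalyst gives 3-[2,6-diacetoxy-4-methoxy-3-(3-methylbut-2-en-1-yl)phenyl]-4-oxo-4H-chromen-7-yl acetate F7. Mild methanolysis (K2CO3, MeOH, 0 °C) comes back at 18 without acid near the prenyl group.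

**Step 1.** Alkylation may run on to di- and trimethyl ethers, or methylate the phloroglucinol nucleus at carbon. The fallback sets out from 1. Exhaustive O-methylation (excess Me2SO4, K2CO3, acetone, reflux) gives 2,4,6-trimethoxybenzaldehyde F8, which can also be bought. Chelation-controlled cleavage of the two methyl ethers ortho to the formyl group (AlCl3, CH2Cl2, reflux) comes back at 2.

## Further compounds

F1 | step 11 | methyl (Z)-2-[3-allyl-2,6-bis(benzyloxy)-4-methoxyphenyl]-3-[5-(benzyloxy)-2-bromophenoxy]acrylate | COC(=O)/C(=C\Oc1cc(OCc2ccccc2)ccc1Br)c1c(OCc2ccccc2)c(CC=C)c(OC)cc1OCc1ccccc1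
F2 | step 9 | methyl (Z)-2-[3-allyl-2,6-bis(benzyloxy)-4-methoxyphenyl]-3-chloroacrylate | COC(=O)/C(=C\Cl)c1c(OCc2ccccc2)c(CC=C)c(OC)cc1OCc1ccccc1
F0 | step 10 | none | none
F3 | step 5 | (E)-1-[3-allyl-2,6-bis(benzyloxy)-4-methoxyphenyl]-2-methoxyethene | CO/C=C/c1c(OCc2ccccc2)c(CC=C)c(OC)cc1OCc1ccccc1
F4 | step 5 | 2-[3-allyl-2,6-bis(benzyloxy)-4-methoxyphenyl]acetaldehyde | O=CCc1c(OCc2ccccc2)c(CC=C)c(OC)cc1OCc1ccccc1
F5 | step 5 | 2-[3-allyl-2,6-bis(benzyloxy)-4-methoxyphenyl]acetic acid | OC(=O)Cc1c(OCc2ccccc2)c(CC=C)c(OC)cc1OCc1ccccc1
F6 | step 13 | 3-(3-allyl-2,6-diacetoxy-4-methoxyphenyl)-4-oxo-4H-chromen-7-yl acetate | C=CCc1c(OC)cc(OC(C)=O)c(-c2coc3cc(OC(C)=O)ccc3c2=O)c1OC(C)=O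
F7 | step 13 | 3-[2,6-diacetoxy-4-methoxy-3-(3-methylbut-2-en-1-yl)phenyl]-4-oxo-4H-chromen-7-yl acetate | COc1cc(OC(C)=O)c(-c2coc3cc(OC(C)=O)ccc3c2=O)c(OC(C)=O)c1CC=C(C)C
F8 | step 1 | 2,4,6-trimethoxybenzaldehyde | COc1cc(OC)c(C=O)c(OC)c1
A1 | alternative 1 | 1-methoxy-3,5-bis(methoxymethoxy)-2-(3-methylbut-2-en-1-yl)benzene | COc1cc(OCOC)cc(OCOC)c1CC=C(C)C
A2 | alternative 1 | 3-methoxy-3-methylbut-1-ene | COC(C)(C)C=C
A3 | alternative 1 | 3,5-bis(methoxymethoxy)benzyne | COCOC1=CC(OCOC)=CC#C1
A4 | alternative 2 | 3-[6-hydroxy-4-methoxy-3-(3-methylbut-2-en-1-yl)-2-(triisopropylsilyloxy)phenyl]-7-(triisopropylsilyloxy)chromen-4-one | COc1cc(O)c(-c2coc3cc(O[Si](C(C)C)(C(C)C)C(C)C)ccc3c2=O)c(O[Si](C(C)C)(C(C)C)C(C)C)c1CC=C(C)C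
A5 | alternative 2 | 3-methoxy-2-(3-methylbut-2-en-1-yl)cyclobut-2-en-1-one | COC1=C(CC=C(C)C)C(=O)C1
A6 | alternative 2 | 7-(triisopropylsilyloxy)-3-[(triisopropylsilyloxy)ethynyl]chromen-4-one | CC(C)[Si](C(C)C)(C(C)C)OC#Cc1coc2cc(O[Si](C(C)C)(C(C)C)C(C)C)ccc2c1=O
A7 | alternative 3 | 7-(allyloxy)-3-[4-methoxy-2,6-bis(methoxymethoxy)-3-(3-methylbut-2-en-1-yl)phenyl]-5,6-dihydro-4H-chromen-4-one | C=CCOC1=CC2=C(CC1)C(=O)C(=CO2)c1c(OCOC)cc(OC)c(CC=C(C)C)c1OCOC
A8 | alternative 3 | 3-(allyloxy)cyclohex-2-en-1-one | C=CCOC1=CC(=O)CCC1
A9 | alternative 3 | (E)-3-methoxy-2-[4-methoxy-2,6-bis(methoxymethoxy)-3-(3-methylbut-2-en-1-yl)phenyl]acryloyl chloride | CO/C=C(/C(Cl)=O)c1c(OCOC)cc(OC)c(CC=C(C)C)c1OCOC
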